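**Retrosynthetic overview**

1. Target 25 comes from its penta-O-benzyl ether 24 by hydrogenolysis; the 4'-methyl ether stays.
2. 24 is cut at C4–C4a and C4''–C4a'' of the two pyranone rings (rings C and C''). This lays bare C4–C3–C3''–C4'', a 2,3-disubstituted succinic acid (bis-Weinreb amide 21) whose side-chain carbons C2 and C2'' are para-alkoxybenzylic aryl ethers: they ionise in acid but are inert to organolithiums at low temperature.
3. 21 comes from bis-carbinol dicarboxylate 15: both aryl ether bonds are made at the aromatic carbon (SNAr on fluoronitroarene 14), so C2–O and C2''–O are never broken; NO2 is then turned into NH2 and Br.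
4. 15 comes from lactones 11 and 5: C2/C3 by asymmetric transfer hydrogenation and Fráter–Seebach alkylation, C3''/C2'' by lactone-enolate acylation and a mirror-image transfer hydrogenation.
5. Ring order: a temporary γ-lactone (5 to 11), then rings C and C'' together in the key step.

Key step: step 11

Assumption: the target is read as 2S,3R,2''R,3''S (both pyranone rings 2,3-trans); flavanone numbering is used throughout, unprimed for the 4-methoxyphenyl half and double-primed for the 4-hydroxyphenyl half, also in open-chain intermediates. Apart from OMe versus OH the two halves are mirror images, so each carbinol centre is set by its own enantiomer of one catalyst.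

**Step 1**
Reactants: 1 ethyl 3-(4-methoxyphenyl)-3-oxopropanoate
Product: 2 ethyl (3S)-3-hydroxy-3-(4-methoxyphenyl)propanoate
Conditions: RuCl[(S,S)-TsDPEN](p-cymene) (1 mol %), HCO2H/Et3N (5:2), 40 °C
Reagents that add atoms: none
Why: Noyori–Ikariya asymmetric transfer hydrogenation of an aryl β-keto ester, in which the (S,S)-ligand should direct hydride to the face that gives the (S)-carbinol, the future C2.

**Step 2**
Reactants: 2 ethyl (3S)-3-hydroxy-3-(4-methoxyphenyl)propanoate, 3 methyl bromoacetate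
Product: 5 ethyl (2S,3R)-2-(4-methoxyphenyl)-5-oxooxolane-3-carboxylate, via hydroxy diester 4 (not isolated)
Conditions: LiN(i-Pr)2 (2.2 equiv), THF, −78 to −20 °C; 3, DMPU, −78 to −30 °C; AcOH; then pyridinium p-toluenesulfonate (cat.), toluene, 45 °C
Reagents that add atoms: none
Why: Fráter–Seebach alkylation, in which the chelated alkoxide–enolate dianion is alkylated on the face away from the aryl group and so sets C3 anti to the C2 oxygen (the later 2,3-trans relation), followed by acyl-transfer lactonization that masks the C2 hydroxyl without touching the benzylic C–O bond.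

**Step 3**
Reactants: 6 4-(benzyloxy)benzoic acid
Product: 8 4-(benzyloxy)-N-methoxy-N-methylbenzamide, via acyl imidazole 7 (not isolated)
Conditions: 1,1'-carbonyldiimidazole, CH2Cl2, rt; MeNHOMe·HCl, rt
Reagents that add atoms: N,O-dimethylhydroxylamine hydrochloride, CNOC.Cl
Why: Standard Weinreb amide synthesis by carboxyl activation as the acyl imidazole and aminolysis.

**Step 4**
Reactants: 5 ethyl (2S,3R)-2-(4-methoxyphenyl)-5-oxooxolane-3-carboxylate, 8 4-(benzyloxy)-N-methoxy-N-methylbenzamide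
Product: 10 ethyl (2S,3R,4S)-4-[4-(benzyloxy)benzoyl]-2-(4-methoxyphenyl)-5-oxooxolane-3-carboxylate, via lithium hemiaminal adduct 9 (not isolated)
Conditions: LiN(SiMe3)2 (1.1 equiv), THF, −78 °C; 8, −78 to −30 °C; AcOH, −78 °C
Reagents that add atoms: none
Why: Crossed Claisen-type C-acylation of a lactone enolate with a Weinreb amide, in which kinetic deprotonation should take the more acidic, less hindered lactone CH2 and not the tertiary C–H next to the ester, the chelated adduct prevents a second addition, and the acyl group settles trans to the neighbouring ester (this centre is still labile).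

**Step 5**
Reactants: 10 ethyl (2S,3R,4S)-4-[4-(benzyloxy)benzoyl]-2-(4-methoxyphenyl)-5-oxooxolane-3-carboxylate
Product: 11 ethyl (2S,3R,4S)-4-[(R)-[4-(benzyloxy)phenyl](hydroxy)methyl]-2-(4-methoxyphenyl)-5-oxooxolane-3-carboxylate
Conditions: RuCl[(R,R)-TsDPEN](p-cymene) (2 mol %), HCO2H/Et3N (5:2), DMF, 35 °C
Reagents that add atoms: none
Why: Asymmetric transfer hydrogenation with dynamic kinetic resolution, in which the (R,R)-catalyst should fix the (R)-carbinol (future C2'') while C3'', which equilibrates through the enol under Et3N, is reduced as the ring epimer with its side chain trans to the ester, so that C3'' mirrors C3.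

**Step 6**
Reactants: 12 1,3,5-trifluoro-2-nitrobenzene, 13 benzyl alcohol
Product: 14 1,5-bis(benzyloxy)-3-fluoro-2-nitrobenzene
Conditions: 13 (2.05 equiv), K2CO3, DMF, 0 °C to rt; crystallisation
Reagents that add atoms: none
Why: Twofold SNAr on a nitro-activated fluoroarene, in which the para fluorine reacts early in DMF and the third substitution is slowed by two donor alkoxy groups, so that the isomer with one ortho and the para benzyloxy group should be the main product and is purified by crystallisation.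

**Step 7**
Reactants: 11 ethyl (2S,3R,4S)-4-[(R)-[4-(benzyloxy)phenyl](hydroxy)methyl]-2-(4-methoxyphenyl)-5-oxooxolane-3-carboxylate, 14 1,5-bis(benzyloxy)-3-fluoro-2-nitrobenzene
Product: 16 (2R,3S)-2-[(S)-[3,5-bis(benzyloxy)-2-nitrophenoxy](4-methoxyphenyl)methyl]-3-[(R)-[4-(benzyloxy)phenyl][3,5-bis(benzyloxy)-2-nitrophenoxy]methyl]butanedioic acid, via dipotassium salt 15 (not isolated)
Conditions: KOH (2.1 equiv), THF/H2O, rt; evaporation, toluene azeotrope; KN(SiMe3)2 (2.1 equiv), 18-crown-6, DMF, 0 °C; 14 (2.4 equiv), 0 °C to rt; aq. KHSO4 (pH 3–4), 0 °C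
Reagents that add atoms: potassium hydroxide, [K+].[OH-]
Why: Saponification of lactone and ester followed by SNAr of the two alkoxides on the ortho-fluoronitroarene forms both aryl ether bonds at the aromatic carbon, so C2 and C2'' keep their configuration, and as carboxylate salts the β-oxido acids should resist retro-aldol cleavage, relactonization and elimination.

**Step 8**
Reactants: 16 the bis(nitroaryl ether) diacid
Product: 18 (2R,3S)-2-[(S)-[3,5-bis(benzyloxy)-2-nitrophenoxy](4-methoxyphenyl)methyl]-3-[(R)-[4-(benzyloxy)phenyl][3,5-bis(benzyloxy)-2-nitrophenoxy]methyl]-N1,N4-dimethoxy-N1,N4-dimethylbutanediamide, via bis(acyl imidazole) 17 (not isolated)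
Conditions: 1,1'-carbonyldiimidazole (2.4 equiv), CH2Cl2, 0 °C to rt; MeNHOMe·HCl (3 equiv), rt
Reagents that add atoms: N,O-dimethylhydroxylamine hydrochloride, CNOC.Cl
Why: Weinreb amide formation through acyl imidazoles without added strong base, which spares the β-aryloxy groups, while the cis-anhydride that this meso-type succinic acid would need is disfavoured by its two large substituents.

**Step 9**
Reactants: 18 the bis(nitroaryl ether) bis-Weinreb amide
Product: 19 (2R,3S)-2-[(S)-[2-amino-3,5-bis(benzyloxy)phenoxy](4-methoxyphenyl)methyl]-3-[(R)-[2-amino-3,5-bis(benzyloxy)phenoxy][4-(benzyloxy)phenyl]methyl]-N1,N4-dimethoxy-N1,N4-dimethylbutanediamide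
Conditions: H2 (1 atm), Pt/C (5 %, sulfided), EtOAc/THF, rt
Reagents that add atoms: none
Why: Chemoselective catalytic hydrogenation of nitro groups over sulfided platinum, which should not hydrogenolyse benzyl ethers, the benzylic aryl ether bonds or the N–O bonds of the amides.

**Step 10**
Reactants: 19 the bis(2-aminoaryl ether) bis-Weinreb amide
Product: 21 (2R,3S)-2-[(S)-[3,5-bis(benzyloxy)-2-bromophenoxy](4-methoxyphenyl)methyl]-3-[(R)-[4-(benzyloxy)phenyl][3,5-bis(benzyloxy)-2-bromophenoxy]methyl]-N1,N4-dimethoxy-N1,N4-dimethylbutanediamide, via bis(diazonium) dibromide 20 (not isolated)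
Conditions: t-BuONO (3 equiv), CuBr2 (3 equiv), MeCN, slow addition of 19, 0 °C to rt
Reagents that add atoms: copper dibromide, Br[Cu]Br
Why: Non-aqueous Sandmeyer bromination, in which in-situ diazotization and copper-mediated bromine transfer replace each amino group by bromine on the carbon between the ether oxygen and a benzyloxy group.

**Step 11**
Reactants: 21 the bis(2-bromoaryl ether) bis-Weinreb amide
Product: 24 (2S,3R)-5,7-bis(benzyloxy)-3-[(2R,3S)-5,7-bis(benzyloxy)-2-[4-(benzyloxy)phenyl]-4-oxochroman-3-yl]-2-(4-methoxyphenyl)chroman-4-one, via bis(aryllithium) 22 (not isolated), via dilithium bis(hemiaminal) 23 (not isolated)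
Conditions: t-BuLi (4.4 equiv), THF/Et2O, −100 to −78 °C; aq. NH4Cl
Reagents that add atoms: none
Why: Each aryl bromide is metalated by t-BuLi at −100 °C (a second equivalent destroys the t-BuBr formed), and each aryl carbanion of 22 attacks the Weinreb amide carbonyl five atoms away to give the lithium hemiaminals of 23, which are held as N-methoxy chelates until protonation and then collapse to the two aryl ketones. The closest known reaction is the Parham cycloacylation of 3-(2-bromoaryloxy)propanoic Weinreb amides to chroman-4-ones, here run in two directions on one succinamide. Ring C (bond C4–C4a) and ring C'' (bond C4''–C4a'') both close in the 6-exo-trig mode. No stereocentre is created: C2 and C2'' are carried over because the benzylic ethers are not ionised under anionic conditions, and C3 and C3'' because the carbonyl carbons stay tetrahedral and cannot enolise before the quench. Chemoselectivity is the demand, since metalation and closure must be faster than removal of the protons next to the amides, which would expel aryloxide from C2 or C2''; the very fast exchange at an aryl bromide flanked by two oxygens, the low temperature and the intramolecular acylation should provide this, and because bromine sits on the carbon between O1 and the future C5 oxygen the carbonyl is attached at C4a and the 5,7-pattern follows.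

**Step 12**
Reactants: 24 the penta-O-benzyl biflavanone
Product: 25 (2S,3R)-3-[(2R,3S)-5,7-dihydroxy-2-(4-hydroxyphenyl)-4-oxochroman-3-yl]-5,7-dihydroxy-2-(4-methoxyphenyl)chroman-4-one
Conditions: H2 (1 atm), Pd/C (10 %), EtOAc/MeOH, rt
Reagents that add atoms: none
Why: Hydrogenolysis of the five benzyl ethers over palladium under neutral conditions should leave the methyl ether, the ketones and the four stereocentres untouched.

**Compound list**

1 | ethyl 3-(4-methoxyphenyl)-3-oxopropanoate | CCOC(=O)CC(=O)c1ccc(OC)cc1 | starting material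
2 | ethyl (3S)-3-hydroxy-3-(4-methoxyphenyl)propanoate | COc1ccc([C@@H](O)CC(=O)OCC)cc1 | intermediate
3 | methyl bromoacetate | COC(=O)CBr | starting material
4 | 1-ethyl 4-methyl (2R)-2-[(S)-hydroxy(4-methoxyphenyl)methyl]butanedioate (not isolated) | COc1ccc([C@@H](O)[C@H](C(=O)OCC)CC(=O)OC)cc1 | intermediate
5 | ethyl (2S,3R)-2-(4-methoxyphenyl)-5-oxooxolane-3-carboxylate (cis) | COc1ccc([C@H]2OC(=O)C[C@H]2C(=O)OCC)cc1 | intermediate
6 | 4-(benzyloxy)benzoic acid | OC(=O)c1ccc(OCc2ccccc2)cc1 | starting material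
7 | 1-[4-(benzyloxy)benzoyl]imidazole (not isolated) | O=C(c1ccc(OCc2ccccc2)cc1)n1ccnc1 | intermediate
8 | 4-(benzyloxy)-N-methoxy-N-methylbenzamide | CON(C)C(=O)c1ccc(OCc2ccccc2)cc1 | intermediate
9 | lithium hemiaminal adduct of the enolate of 5 with 8 (not isolated) | COc1ccc([C@H]2OC(=O)[C@H](C(O[Li])(N(C)OC)c3ccc(OCc4ccccc4)cc3)[C@H]2C(=O)OCC)cc1 | intermediate
10 | ethyl (2S,3R,4S)-4-[4-(benzyloxy)benzoyl]-2-(4-methoxyphenyl)-5-oxooxolane-3-carboxylate | COc1ccc([C@H]2OC(=O)[C@H](C(=O)c3ccc(OCc4ccccc4)cc3)[C@H]2C(=O)OCC)cc1 | intermediate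
11 | ethyl (2S,3R,4S)-4-[(R)-[4-(benzyloxy)phenyl](hydroxy)methyl]-2-(4-methoxyphenyl)-5-oxooxolane-3-carboxylate | COc1ccc([C@H]2OC(=O)[C@H]([C@@H](O)c3ccc(OCc4ccccc4)cc3)[C@H]2C(=O)OCC)cc1 | intermediate
12 | 1,3,5-trifluoro-2-nitrobenzene | [O-][N+](=O)c1c(F)cc(F)cc1F | starting material
13 | benzyl alcohol | OCc1ccccc1 | starting material
14 | 1,5-bis(benzyloxy)-3-fluoro-2-nitrobenzene | [O-][N+](=O)c1c(F)cc(OCc2ccccc2)cc1OCc1ccccc1 | intermediate
15 | dipotassium (2R,3S)-2-[(S)-hydroxy(4-methoxyphenyl)methyl]-3-[(R)-[4-(benzyloxy)phenyl](hydroxy)methyl]butanedioate (not isolated) | COc1ccc([C@@H](O)[C@H](C(=O)[O-])[C@H](C(=O)[O-])[C@@H](O)c2ccc(OCc3ccccc3)cc2)cc1.[K+].[K+] | intermediate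
16 | (2R,3S)-2-[(S)-[3,5-bis(benzyloxy)-2-nitrophenoxy](4-methoxyphenyl)methyl]-3-[(R)-[4-(benzyloxy)phenyl][3,5-bis(benzyloxy)-2-nitrophenoxy]methyl]butanedioic acid | COc1ccc([C@@H](Oc2cc(OCc3ccccc3)cc(OCc3ccccc3)c2[N+](=O)[O-])[C@H](C(=O)O)[C@H](C(=O)O)[C@@H](Oc2cc(OCc3ccccc3)cc(OCc3ccccc3)c2[N+](=O)[O-])c2ccc(OCc3ccccc3)cc2)cc1 | intermediate
17 | bis(acyl imidazole) of 16 (not isolated) | COc1ccc([C@@H](Oc2cc(OCc3ccccc3)cc(OCc3ccccc3)c2[N+](=O)[O-])[C@H](C(=O)n2ccnc2)[C@H](C(=O)n2ccnc2)[C@@H](Oc2cc(OCc3ccccc3)cc(OCc3ccccc3)c2[N+](=O)[O-])c2ccc(OCc3ccccc3)cc2)cc1 | intermediate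
18 | (2R,3S)-2-[(S)-[3,5-bis(benzyloxy)-2-nitrophenoxy](4-methoxyphenyl)methyl]-3-[(R)-[4-(benzyloxy)phenyl][3,5-bis(benzyloxy)-2-nitrophenoxy]methyl]-N1,N4-dimethoxy-N1,N4-dimethylbutanediamide | COc1ccc([C@@H](Oc2cc(OCc3ccccc3)cc(OCc3ccccc3)c2[N+](=O)[O-])[C@H](C(=O)N(C)OC)[C@H](C(=O)N(C)OC)[C@@H](Oc2cc(OCc3ccccc3)cc(OCc3ccccc3)c2[N+](=O)[O-])c2ccc(OCc3ccccc3)cc2)cc1 | intermediate
19 | (2R,3S)-2-[(S)-[2-amino-3,5-bis(benzyloxy)phenoxy](4-methoxyphenyl)methyl]-3-[(R)-[2-amino-3,5-bis(benzyloxy)phenoxy][4-(benzyloxy)phenyl]methyl]-N1,N4-dimethoxy-N1,N4-dimethylbutanediamide | COc1ccc([C@@H](Oc2cc(OCc3ccccc3)cc(OCc3ccccc3)c2N)[C@H](C(=O)N(C)OC)[C@H](C(=O)N(C)OC)[C@@H](Oc2cc(OCc3ccccc3)cc(OCc3ccccc3)c2N)c2ccc(OCc3ccccc3)cc2)cc1 | intermediate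
20 | bis(diazonium) dibromide of 19 (not isolated) | COc1ccc([C@@H](Oc2cc(OCc3ccccc3)cc(OCc3ccccc3)c2[N+]#N)[C@H](C(=O)N(C)OC)[C@H](C(=O)N(C)OC)[C@@H](Oc2cc(OCc3ccccc3)cc(OCc3ccccc3)c2[N+]#N)c2ccc(OCc3ccccc3)cc2)cc1.[Br-].[Br-] | intermediate
21 | (2R,3S)-2-[(S)-[3,5-bis(benzyloxy)-2-bromophenoxy](4-methoxyphenyl)methyl]-3-[(R)-[4-(benzyloxy)phenyl][3,5-bis(benzyloxy)-2-bromophenoxy]methyl]-N1,N4-dimethoxy-N1,N4-dimethylbutanediamide (key-step precursor) | COc1ccc([C@@H](Oc2cc(OCc3ccccc3)cc(OCc3ccccc3)c2Br)[C@H](C(=O)N(C)OC)[C@H](C(=O)N(C)OC)[C@@H](Oc2cc(OCc3ccccc3)cc(OCc3ccccc3)c2Br)c2ccc(OCc3ccccc3)cc2)cc1 | intermediate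
22 | bis(aryllithium) from 21 (not isolated) | COc1ccc([C@@H](Oc2cc(OCc3ccccc3)cc(OCc3ccccc3)c2[Li])[C@H](C(=O)N(C)OC)[C@H](C(=O)N(C)OC)[C@@H](Oc2cc(OCc3ccccc3)cc(OCc3ccccc3)c2[Li])c2ccc(OCc3ccccc3)cc2)cc1 | intermediate
23 | dilithium bis(hemiaminal) of the doubly cyclised product (not isolated) | COc1ccc([C@H]2Oc3cc(OCc4ccccc4)cc(OCc4ccccc4)c3C(O[Li])(N(C)OC)[C@@H]2[C@@H]2C(O[Li])(N(C)OC)c3c(OCc4ccccc4)cc(OCc4ccccc4)cc3O[C@H]2c2ccc(OCc3ccccc3)cc2)cc1 | intermediate
24 | (2S,3R)-5,7-bis(benzyloxy)-3-[(2R,3S)-5,7-bis(benzyloxy)-2-[4-(benzyloxy)phenyl]-4-oxochroman-3-yl]-2-(4-methoxyphenyl)chroman-4-one | COc1ccc([C@H]2Oc3cc(OCc4ccccc4)cc(OCc4ccccc4)c3C(=O)[C@@H]2[C@@H]2C(=O)c3c(OCc4ccccc4)cc(OCc4ccccc4)cc3O[C@H]2c2ccc(OCc3ccccc3)cc2)cc1 | intermediate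
25 | (2S,3R)-3-[(2R,3S)-5,7-dihydroxy-2-(4-hydroxyphenyl)-4-oxochroman-3-yl]-5,7-dihydroxy-2-(4-methoxyphenyl)chroman-4-one | COc1ccc([C@H]2Oc3cc(O)cc(O)c3C(=O)[C@@H]2[C@@H]2C(=O)c3c(O)cc(O)cc3O[C@H]2c2ccc(O)cc2)cc1 | target

**Step count**

Total: 12 steps. Longest linear sequence: 10 steps (1 → 2 → 5 → 10 → 11 → 16 → 18 → 19 → 21 → 24 → 25); steps 3 and 6 are side branches.

**Steps most likely to fail**

Step 11 (key step). The alkyllithium or the aryllithium may abstract a proton next to an amide carbonyl, after which aryloxide is lost from C2 or C2''; t-BuLi may also add to an amide, or only one ring may close. The fallback changes the acyl acceptor to a lithium carboxylate, whose α-hydrogens are not acidic, so enolisation and β-elimination are shut off. It sets out from 16. Hydrogenation over sulfided Pt/C gives the bis(2-aminoaryl ether) diacid F1. Diazotization and bromination (t-BuONO, CuBr2, MeCN) give the bis(2-bromoaryl ether) diacid F2. F2 is turned into its dilithium salt with LiN(SiMe3)2 (2.1 equiv, THF, −78 °C) and treated with t-BuLi (4.4 equiv, −100 to 0 °C); the aryllithiums add to the carboxylates, and mild aqueous work-up of the gem-diolates returns the route to 24. This is the original form of the Parham cycloacylation.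

Step 7. Aryl transfer to two hindered alkoxides held in a poorly soluble polyanion may be slow, and residual hydroxide may consume 14. The fallback takes the carboxyl carbons out of play by an oxidation-state detour. It sets out from 11. LiAlH4 (THF, 0 °C) gives the tetrol (2S,3R)-2-[(S)-hydroxy(4-methoxyphenyl)methyl]-3-[(R)-[4-(benzyloxy)phenyl](hydroxy)methyl]butane-1,4-diol F3. i-Pr3SiCl and imidazole silylate the two primary hydroxyls to give the bis(silyl ether) F4. NaH and 14 in DMF (0 °C to rt) give the bis(nitroaryl ether) F5. Bu4NF in THF frees the diol F6. Oxidation with TEMPO (cat.) and PhI(OAc)2 in MeCN/H2O brings the route back to 16.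

Step 10. The aryl radical may escape before bromine transfer, by 1,5-hydrogen transfer from the benzylic ether carbon or by cyclisation onto ring B, and the diazonium ion may couple with unreacted electron-rich aniline. The fallback changes the halogen and the way it is delivered. It sets out from 19. Diazotization in the presence of iodine (t-BuONO, I2, MeCN) gives the bis(2-iodoaryl ether) bis-Weinreb amide F7; iodine-atom transfer from I2 is close to diffusion control and should outrun the intramolecular radical pathways. F7 then undergoes iodine–lithium exchange (t-BuLi, 4.4 equiv, THF/Et2O, −100 °C) and the same twofold ring closure, and the route comes back at 24.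

**Further compounds**

F1 | step 11 | (2R,3S)-2-[(S)-[2-amino-3,5-bis(benzyloxy)phenoxy](4-methoxyphenyl)methyl]-3-[(R)-[2-amino-3,5-bis(benzyloxy)phenoxy][4-(benzyloxy)phenyl]methyl]butanedioic acid | COc1ccc([C@@H](Oc2cc(OCc3ccccc3)cc(OCc3ccccc3)c2N)[C@H](C(=O)O)[C@H](C(=O)O)[C@@H](Oc2cc(OCc3ccccc3)cc(OCc3ccccc3)c2N)c2ccc(OCc3ccccc3)cc2)cc1
F2 | step 11 | (2R,3S)-2-[(S)-[3,5-bis(benzyloxy)-2-bromophenoxy](4-methoxyphenyl)methyl]-3-[(R)-[4-(benzyloxy)phenyl][3,5-bis(benzyloxy)-2-bromophenoxy]methyl]butanedioic acid | COc1ccc([C@@H](Oc2cc(OCc3ccccc3)cc(OCc3ccccc3)c2Br)[C@H](C(=O)O)[C@H](C(=O)O)[C@@H](Oc2cc(OCc3ccccc3)cc(OCc3ccccc3)c2Br)c2ccc(OCc3ccccc3)cc2)cc1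
F3 | step 7 | (2S,3R)-2-[(S)-hydroxy(4-methoxyphenyl)methyl]-3-[(R)-[4-(benzyloxy)phenyl](hydroxy)methyl]butane-1,4-diol | COc1ccc([C@@H](O)[C@H](CO)[C@H](CO)[C@@H](O)c2ccc(OCc3ccccc3)cc2)cc1
F4 | step 7 | 1,4-bis-O-(triisopropylsilyl) ether of F3 | COc1ccc([C@@H](O)[C@H](CO[Si](C(C)C)(C(C)C)C(C)C)[C@H](CO[Si](C(C)C)(C(C)C)C(C)C)[C@@H](O)c2ccc(OCc3ccccc3)cc2)cc1
F5 | step 7 | bis[3,5-bis(benzyloxy)-2-nitrophenyl] ether of F4 | COc1ccc([C@@H](Oc2cc(OCc3ccccc3)cc(OCc3ccccc3)c2[N+](=O)[O-])[C@H](CO[Si](C(C)C)(C(C)C)C(C)C)[C@H](CO[Si](C(C)C)(C(C)C)C(C)C)[C@@H](Oc2cc(OCc3ccccc3)cc(OCc3ccccc3)c2[N+](=O)[O-])c2ccc(OCc3ccccc3)cc2)cc1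
F6 | step 7 | (2S,3R)-2-[(S)-[3,5-bis(benzyloxy)-2-nitrophenoxy](4-methoxyphenyl)methyl]-3-[(R)-[4-(benzyloxy)phenyl][3,5-bis(benzyloxy)-2-nitrophenoxy]methyl]butane-1,4-diol | COc1ccc([C@@H](Oc2cc(OCc3ccccc3)cc(OCc3ccccc3)c2[N+](=O)[O-])[C@H](CO)[C@H](CO)[C@@H](Oc2cc(OCc3ccccc3)cc(OCc3ccccc3)c2[N+](=O)[O-])c2ccc(OCc3ccccc3)cc2)cc1
F7 | step 10 | (2R,3S)-2-[(S)-[3,5-bis(benzyloxy)-2-iodophenoxy](4-methoxyphenyl)methyl]-3-[(R)-[4-(benzyloxy)phenyl][3,5-bis(benzyloxy)-2-iodophenoxy]methyl]-N1,N4-dimethoxy-N1,N4-dimethylbutanediamide | COc1ccc([C@@H](Oc2cc(OCc3ccccc3)cc(OCc3ccccc3)c2I)[C@H](C(=O)N(C)OC)[C@H](C(=O)N(C)OC)[C@@H](Oc2cc(OCc3ccccc3)cc(OCc3ccccc3)c2I)c2ccc(OCc3ccccc3)cc2)cc1
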